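Temperature opened the meeting: the flasks share one charge and 12 h, and differ in their bath.

common to all: starting material 0.10 M; free catalyst 0.50 mM; time 12 h

| flask | temperature |
|---|---|
| south-east | 40 °C |
| south-west | 70 °C |
| north-west | 85 °C |
| north-east | 55 °C |

    starting material + free catalyst → catalyst intermediate A (k1 = 1.9 M⁻¹ s⁻¹, Ea1 = 47.0 kJ mol⁻¹)
    catalyst intermediate A → catalyst intermediate B (k2 = 5.4 s⁻¹, Ea2 = 89.0 kJ mol⁻¹)
    catalyst intermediate B → free catalyst + target (k3 = 0.036 s⁻¹, Ea3 = 104 kJ mol⁻¹)
    target ⇌ isomer of the product (K4 = 4.3, k4 = 7.3 × 10⁻⁵ s⁻¹, Ea4 = 122 kJ mol⁻¹, ΔH4 = −33.0 kJ mol⁻¹)
    (constants at 70 °C)

- the constants hold at 70 °C; other temperatures follow from the activation energies and enthalpies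

- the flask with the highest amount of target, in percent of the starting material charged ("all alike" if they lie within 1.5 percentage points) (south-east / south-west / north-west / north-east / all alike)
- final target, as a percentage of the starting material charged, in south-east
- final target, as a percentage of the starting material charged, in south-west
- final target, as a percentage of the starting material charged, in north-west
- final target, as a percentage of the starting material charged, in north-east

The kineticist argued that catalyst intermediate B holds the catalyst while starting material is plentiful. At 70 °C its formation at 5.4 s⁻¹ outruns its exit at 0.036 s⁻¹. In north-east, at 55 °C, its exit constant of 0.00680 s⁻¹ stays below the 0.0895 s⁻¹ at which free catalyst is captured at full charge. So, for north-east while starting material is plentiful, she called that exit the rate-limiting step and catalyst intermediate B the resting state.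

She counted in powers of ten. At 70 °C the charge is 200 times the catalyst, so turning it over through that exit takes about 1.54 h. Cooling to 55 °C adds 0.724 powers of ten, and cooling to 40 °C adds 1.52. For north-east that gives 8.17 h, the clearing time, meaning the charge-to-catalyst ratio divided by the exit constant. For south-east it gives 50.7 h.

The process chemist took south-east first: its clearing time is longer than the run, so he expected target of about 23.7%. By his reckoning north-east clears within the run, and its clearing time is shorter than the 16.4 h relaxation half-life of target and isomer. He dated the average target to the middle of the clearing time and let it isomerise at 1.03 × 10⁻⁵ s⁻¹, which leaves about 74.5%.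

The analyst answered for the hot flasks. In south-west, at 70 °C, the relaxation half-life of 2.14 h is shorter than the run, so the analyst expected thermodynamic control there. South-west should sit near 18.9%, and north-west near 27.4%. The meeting's pick was north-east.

The forecast gives 21.8% for south-east, 21.3% for south-west, 27.4% for north-west and 76.7% for north-east, names north-east, where “the slow isomerisation has only partly eroded the target”, and differs from the meeting in its south-east, south-west and north-east figures but not in its winner.

The highest target stands in north-east at 77.0%, with 22.2% in south-east, 21.3% in south-west and 27.4% in north-west. The north-east flask keeps 0.22% of its starting material at 12.0 h, beside 22.8% isomer. Read at 3.0 h, the north-east clearing time puts 36.7% of the charge through the cycle, and that flask holds 66.1% starting material.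

The constants were set for the occasion.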